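## Retrosynthetic overview

1. Feature: the ketone carbons C4(A) and C4(B) of the two chromanone rings are 1,4-related across the C3(A)–C3(B) bond. Diketone 18 is therefore traced back, by C=C cleavage, to cyclobutene 16, whose ring is C4(A)=C4(B)–C3(B)–C3(A).
2. 16 is cut at C3(A)–C4(A) and C3(B)–C4(B). A transannular alkyne plus (E)-alkene [2+2] photocycloaddition in the 12-membered macrocycle 15 closes both pyran rings and the four-membered ring at once, and sets C3(A) and C3(B) from the C2 centres already present.
3. 15 is cut at both C2–O1 bonds. Diarylacetylene 12 and the C2-symmetric (R,R)-(E)-enediol 5 are joined by two Mitsunobu inversions, the second closing the macrocycle, so neither zerovalent palladium nor base meets the allylic aryl ethers.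
4. 12 comes from iodophenol 7 and alkyne 11 by Sonogashira coupling. 5 comes from an aryl vinyl carbinol by kinetic resolution and metathesis homodimerisation. The C2-aryl oxygens travel as tert-butyl carbonates rather than donor ethers, so the benzylic–allylic carbinols react by SN2 and do not ionise.
5. Ring order: macrocycle (step 12), then two pyrans plus cyclobutene (step 13), then opening of the cyclobutene to the two ketones (step 14), then global acidolysis (step 15).

Key step: step 13

Assumptions:
- Unit A is the 7-hydroxyflavanone half and unit B the 5,7-dihydroxyflavanone half. Flavanone numbering with the unit letter is used for all intermediates.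
- The target is (2S,3R) in both units, which is 2,3-trans.
- Ar stands for 4-(tert-butoxycarbonyloxy)phenyl.
- 4-Iodoresorcinol is taken as a catalogue compound. It is otherwise one step from resorcinol and ICl.

## Route

Step 1
Reactants: 1 4-hydroxybenzaldehyde
Product: 2 tert-butyl 4-formylphenyl carbonate
Conditions: Boc2O (1.1 equiv), DMAP (5 mol %), CH2Cl2, rt
Reagents that add atoms: di-tert-butyl dicarbonate CC(C)(C)OC(=O)OC(=O)OC(C)(C)C
Why: DMAP-catalysed O-acylation of the phenol leaves the aldehyde untouched, and the carbonate turns the para oxygen from a strong donor into a nearly neutral substituent, as the later benzylic SN2 steps require, while remaining removable with acid at the end.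

Step 2
Reactants: 2 tert-butyl 4-formylphenyl carbonate
Product: 3 rac-tert-butyl 4-(1-hydroxyprop-2-en-1-yl)phenyl carbonate
Conditions: CH2=CHMgBr (1.05 equiv), THF, −78 °C; sat. aq NH4Cl at −78 °C
Reagents that add atoms: vinylmagnesium bromide C=C[Mg]Br
Why: Grignard 1,2-addition to the aldehyde is far faster at −78 °C than attack on the hindered tert-butyl carbonate, the cold quench prevents carbonate migration to the new alkoxide, and the carbinol centre is formed racemic on purpose.

Step 3
Reactants: 3 rac-tert-butyl 4-(1-hydroxyprop-2-en-1-yl)phenyl carbonate
Product: 4 tert-butyl 4-[(1R)-1-hydroxyprop-2-en-1-yl]phenyl carbonate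
Conditions: Ti(O-i-Pr)4 (0.15 equiv), D-(−)-diisopropyl tartrate (0.18 equiv), t-BuOOH (0.6 equiv), 4 Å MS, CH2Cl2, −20 °C
Reagents that add atoms: none
Why: Sharpless kinetic resolution, in which the (S)-carbinol is the fast-epoxidised enantiomer with the D-(−)-tartrate, so running slightly past half conversion should leave the (R)-alcohol in high enantiomeric purity, and this selects the configuration that becomes C2(A) and C2(B) after inversion.

Step 4
Reactants: 4 tert-butyl 4-[(1R)-1-hydroxyprop-2-en-1-yl]phenyl carbonate (two molecules)
Product: 5 (1R,4R,2E)-1,4-bis[4-(tert-butoxycarbonyloxy)phenyl]but-2-ene-1,4-diol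
Conditions: second-generation Hoveyda–Grubbs catalyst RuCl2(H2IMes)(=CH-C6H4-2-O-i-Pr) (5 mol %), 1,4-benzoquinone (10 mol %), CH2Cl2 (1 M), 40 °C, argon sparge
Reagents that add atoms: none
Why: Olefin cross-metathesis (homodimerisation) of the terminal allylic alcohol, driven by loss of ethene, should give the favoured (E)-alkene without touching the carbinol centres, benzoquinone suppresses ruthenium hydride isomerisation to the ketone, and pairing of two enriched monomers moves most of the minor enantiomer into the separable meso diol.

Step 5
Reactants: 6 4-iodoresorcinol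
Product: 7 2-iodo-5-(methoxymethoxy)phenol
Conditions: MOMCl (1.0 equiv), i-Pr2NEt (1.1 equiv), CH2Cl2, 0 °C
Reagents that add atoms: chloromethyl methyl ether COCCl
Why: In this O-alkylation (MOM protection) with one equivalent of reagent, the hydroxyl para to iodine is the less hindered one and is not engaged with the halogen, so it should react first, as in the known monoalkylation of 4-haloresorcinols.

Step 6
Reactants: 8 2,4,6-trihydroxybenzaldehyde
Product: 9 2-hydroxy-4,6-bis(methoxymethoxy)benzaldehyde
Conditions: MOMCl (2.1 equiv), i-Pr2NEt (2.5 equiv), CH2Cl2, 0 °C to rt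
Reagents that add atoms: chloromethyl methyl ether COCCl
Why: In this chelation-controlled MOM protection the hydroxyl hydrogen-bonded to the formyl group is deactivated, and because the two ortho hydroxyls are equivalent only one bis-ether can form, which fixes the oxygen pattern of ring A of unit B without a regiochemical question.

Step 7
Reactants: 9 2-hydroxy-4,6-bis(methoxymethoxy)benzaldehyde
Product: 10 2,4-bis(methoxymethoxy)-6-(triisopropylsilyloxy)benzaldehyde
Conditions: TIPSCl, imidazole, DMF, rt to 40 °C
Reagents that add atoms: chlorotriisopropylsilane CC(C)[Si](Cl)(C(C)C)C(C)C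
Why: Imidazole-promoted silylation caps the last phenol with a bulky group that resists O-to-O migration in the next step, and the chloride is used instead of the triflate so that the aryl MOM ethers are not activated.

Step 8
Reactants: 10 2,4-bis(methoxymethoxy)-6-(triisopropylsilyloxy)benzaldehyde
Product: 11 [2-ethynyl-3,5-bis(methoxymethoxy)phenoxy]triisopropylsilane
Conditions: TMSCHN2, n-BuLi (1.2 equiv each), THF, −78 °C; then 10, −78 °C to rt
Reagents that add atoms: (trimethylsilyl)diazomethane C[Si](C)(C)C=[N+]=[N-]
Why: In the Colvin rearrangement the strongly nucleophilic lithiated diazo reagent adds even to this electron-rich, doubly ortho-substituted aldehyde, silanolate and N2 are lost, and the 1,2-hydride shift of the alkylidene carbene gives the terminal alkyne without the methanolic base that would strip the silyl ether.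

Step 9
Reactants: 7 2-iodo-5-(methoxymethoxy)phenol; 11 [2-ethynyl-3,5-bis(methoxymethoxy)phenoxy]triisopropylsilane
Product: 12 2-{[2,4-bis(methoxymethoxy)-6-(triisopropylsilyloxy)phenyl]ethynyl}-5-(methoxymethoxy)phenol
Conditions: PdCl2(PPh3)2 (3 mol %), CuI (5 mol %), Et3N, THF, rt, argon
Reagents that add atoms: none
Why: In this Sonogashira coupling the aryl iodide reacts at room temperature, where 5-endo cyclisation of the ortho-alkynylphenol to a benzofuran is slow, so the diarylacetylene is obtained directly with one ortho phenol free and the other silylated.

Step 10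
Reactants: 12 the diarylacetylene with free unit-A phenol; 5 the (R,R)-(E)-enediol
Product: 13 (1R,4S,2E)-1,4-di-Ar-4-aryloxybut-2-en-1-ol, in which the aryloxy group is the O1(A) phenoxide of 12, C2(A) is S and the remaining carbinol is R
Conditions: 5 (3 equiv), PPh3, DIAD (1.2 equiv each), toluene, −20 to 0 °C; surplus 5 recovered
Reagents that add atoms: none
Why: In this Mitsunobu etherification the phenol displaces the alkoxyphosphonium salt of one of the two homotopic hydroxyls by SN2 with inversion, which sets C2(A) as S, while the carbonate-bearing aryl group, the withdrawing oxygen at the far allylic position, the hindered internal alkene carbon and the cold non-polar medium all disfavour ionisation and SN2' attack, and any leak in configuration ends in a separable diastereomer rather than in the enantiomer.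

Step 11
Reactants: 13 the mono-ether
Product: 14 the seco phenol, which is 13 with free O1(B)–H in place of the silyl ether
Conditions: Et3N·3HF, THF, 0 °C to rt
Reagents that add atoms: none
Why: Fluoride cleavage of the phenolic silyl ether in a weakly acidic medium spares the aryl carbonates, the MOM ethers and the allylic aryl ether, and generates no free phenoxide that could add to the neighbouring alkyne.

Step 12
Reactants: 14 the seco phenol
Product: 15 the (S,S,E)-12-membered macrocycle with ring path C2(A)H(Ar)–C3(A)H=C3(B)H–C2(B)H(Ar)–O1(B)–C8a(B)–C4a(B)–C4(B)≡C4(A)–C4a(A)–C8a(A)–O1(A), and OMOM at C7(A), C5(B) and C7(B)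
Conditions: PPh3, DIAD (4 equiv each), toluene, 0 °C to rt, slow addition of 14 (final 1 mM)
Reagents that add atoms: none
Why: In this intramolecular Mitsunobu etherification under high dilution the SN2 inversion of the (R)-carbinol sets C2(B) as S, and the ring should be nearly free of strain because the two aryl rings can turn about the alkyne axis until the O1(A) to O1(B) distance fits the (E)-butenediyl bridge.

Step 13
Reactants: 15 the (S,S,E)-macrocycle
Product: 16 the cyclobutene-fused bis-benzopyran, with cyclobutene C4(A)=C4(B)–C3(B)H–C3(A)H and each C3–C4 edge shared with a 2-Ar-dihydropyran; H3(A) and H3(B) are trans, H2 and H3 are trans in both pyrans, and C2(A), C3(A), C3(B), C2(B) are all S (the C3 centres have the same spatial arrangement as in the target, and their descriptor differs only because C4 ranks lower here)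
Conditions: thioxanthone (20 mol %), 385–395 nm LED, degassed MeCN–CH2Cl2 (1 mM), −10 °C
Reagents that add atoms: none
Why: Proposed new method: Triplet energy transfer from thioxanthone should excite only the diarylacetylene, since the isolated alkene and the aryl carbonates lie much higher, and its diradical-like triplet attacks the (E)-alkene stacked across the ring at about van der Waals distance to give a 1,4-diradical (aryl-stabilised vinyl radical plus secondary alkyl radical) that closes after intersystem crossing; the closest known reaction types are the [2+2] photocycloaddition of diphenylacetylenes with alkenes to 1,2-diarylcyclobutenes and the [2+2] cycloisomerisation of 1,7-enynes to bicyclo[4.2.0]oct-1(8)-enes, neither of which has been run across a macrocycle. The first C4–C3 bond closes the dihydropyran of its unit in a 6-exo-trig mode through the four-atom tether C4a–C8a–O1–C2, and the radical recombination at C4–C3 of the other unit closes the cyclobutene as a four-membered closure and, through the identical second tether, the second dihydropyran at the same moment. C3(A) and C3(B) are the new stereocentres: their mutual trans relation follows from addition to one face of the (E)-alkene by a short-lived, ring-constrained diradical, and their relation to C2 follows from which alkene face looks at the alkyne. That face is fixed by the (S)-centres C2(A) and C2(B), because in the conformer free of allylic 1,3-strain each H2 eclipses the double bond, both ring oxygens sit on one face and hold the alkyne over it, both Ar groups point outwards, and bonding on this face places H2 anti to H3, which is the 2,3-trans relation of the target in both units. The step needs parallel rather than crossed regiochemistry, selective excitation and survival of the product: the two equal tethers allow only C4(A) to C3(A) and C4(B) to C3(B), long-wavelength sensitisation avoids the singlet photochemistry of the aryl allyl ethers and of the cis-stilbene unit of 16 (photo-Claisen shift, 6π closure, ring opening), and the low temperature holds back thermal conrotatory opening of 16 to the bis-chromene diene.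

Step 14
Reactants: 16 the cyclobutene-fused bis-benzopyran
Product: 18 (2S,3R)-configured protected biflavanone (both units 2S,3R; OMOM at C7(A), C5(B), C7(B); tert-butyl carbonates on both C2-aryl groups), via keto methoxy-hydroperoxide 17 (not isolated)
Conditions: O3, CH2Cl2–MeOH 4:1, NaHCO3, Sudan Red 7B, −78 °C; then Me2S, −78 °C to rt
Reagents that add atoms: ozone [O-][O+]=O; methanol CO (held only in 17)
Why: In this ozonolysis by the Criegee mechanism the strained, tetrasubstituted, doubly aryl-conjugated C4(A)=C4(B) bond is by far the most ozonophilic site, methanol traps the carbonyl oxide (expected on the more donor-substituted C4(B)) so that no strained bicyclic ozonide has to form, the indicator dye stops the gas flow before the MOM-bearing rings are attacked, and no stereocentre is touched.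

Step 15
Reactants: 18 the protected biflavanone
Product: 19 target, (2S,3R)-3-[(2S,3R)-5,7-dihydroxy-2-(4-hydroxyphenyl)-4-oxochroman-3-yl]-7-hydroxy-2-(4-hydroxyphenyl)chroman-4-one
Conditions: HCl (1.25 M in MeOH), THF, 40 °C
Reagents that add atoms: none
Why: Acid-catalysed acetal exchange of the three MOM ethers and acidolysis of the two tert-butyl carbonates occur in one operation, acid (unlike base) does not open the flavanones by retro-oxa-Michael elimination so C2 is kept, acid enolisation can only move C3(A) and C3(B) towards the favoured 2,3-trans arrangement already present, and the mild conditions stay clear of Paal–Knorr dehydration of the 1,4-diketone.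

## Compound list

1 | 4-hydroxybenzaldehyde | O=Cc1ccc(O)cc1 | starting material
2 | tert-butyl 4-formylphenyl carbonate | O=Cc1ccc(OC(=O)OC(C)(C)C)cc1 | intermediate
3 | rac-tert-butyl 4-(1-hydroxyprop-2-en-1-yl)phenyl carbonate | C=CC(O)c1ccc(OC(=O)OC(C)(C)C)cc1 | intermediate
4 | tert-butyl 4-[(1R)-1-hydroxyprop-2-en-1-yl]phenyl carbonate | C=C[C@@H](O)c1ccc(OC(=O)OC(C)(C)C)cc1 | intermediate
5 | (1R,4R,2E)-1,4-bis[4-(tert-butoxycarbonyloxy)phenyl]but-2-ene-1,4-diol | O[C@@H](c1ccc(OC(=O)OC(C)(C)C)cc1)/C=C/[C@@H](O)c1ccc(OC(=O)OC(C)(C)C)cc1 | intermediate
6 | 4-iodoresorcinol | Oc1ccc(I)c(O)c1 | starting material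
7 | 2-iodo-5-(methoxymethoxy)phenol | COCOc1ccc(I)c(O)c1 | intermediate
8 | 2,4,6-trihydroxybenzaldehyde | O=Cc1c(O)cc(O)cc1O | starting material
9 | 2-hydroxy-4,6-bis(methoxymethoxy)benzaldehyde | O=Cc1c(O)cc(OCOC)cc1OCOC | intermediate
10 | 2,4-bis(methoxymethoxy)-6-(triisopropylsilyloxy)benzaldehyde | O=Cc1c(O[Si](C(C)C)(C(C)C)C(C)C)cc(OCOC)cc1OCOC | intermediate
11 | [2-ethynyl-3,5-bis(methoxymethoxy)phenoxy]triisopropylsilane | C#Cc1c(O[Si](C(C)C)(C(C)C)C(C)C)cc(OCOC)cc1OCOC | intermediate
12 | 2-{[2,4-bis(methoxymethoxy)-6-(triisopropylsilyloxy)phenyl]ethynyl}-5-(methoxymethoxy)phenol | Oc1cc(OCOC)ccc1C#Cc1c(O[Si](C(C)C)(C(C)C)C(C)C)cc(OCOC)cc1OCOC | intermediate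
13 | mono-ether, C2(A) S, carbinol R, (E) | O[C@@H](c1ccc(OC(=O)OC(C)(C)C)cc1)/C=C/[C@@H](c1ccc(OC(=O)OC(C)(C)C)cc1)Oc1cc(OCOC)ccc1C#Cc1c(O[Si](C(C)C)(C(C)C)C(C)C)cc(OCOC)cc1OCOC | intermediate
14 | seco phenol, C2(A) S, carbinol R, (E) | O[C@@H](c1ccc(OC(=O)OC(C)(C)C)cc1)/C=C/[C@@H](c1ccc(OC(=O)OC(C)(C)C)cc1)Oc1cc(OCOC)ccc1C#Cc1c(O)cc(OCOC)cc1OCOC | intermediate
15 | (S,S,E)-12-membered diarylacetylene/alkene macrocycle (key-step precursor) | [C@@H]1(c2ccc(OC(=O)OC(C)(C)C)cc2)/C=C/[C@@H](c2ccc(OC(=O)OC(C)(C)C)cc2)Oc2cc(OCOC)cc(OCOC)c2C#Cc2ccc(OCOC)cc2O1 | intermediate
16 | cyclobutene-fused bis-benzopyran (key-step product) | C1=3c2ccc(OCOC)cc2O[C@H](c2ccc(OC(=O)OC(C)(C)C)cc2)[C@H]1[C@H]1C3c2c(OCOC)cc(OCOC)cc2O[C@@H]1c1ccc(OC(=O)OC(C)(C)C)cc1 | intermediate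
17 | keto methoxy-hydroperoxide, ketone at C4(A), C4(B)(OMe)(OOH), peroxyketal carbon of no defined configuration | O=C1c2ccc(OCOC)cc2O[C@H](c2ccc(OC(=O)OC(C)(C)C)cc2)[C@H]1[C@H]1C(OC)(OO)c2c(OCOC)cc(OCOC)cc2O[C@@H]1c1ccc(OC(=O)OC(C)(C)C)cc1 | intermediate
18 | protected biflavanone, 2S,3R in both units | O=C1c2ccc(OCOC)cc2O[C@H](c2ccc(OC(=O)OC(C)(C)C)cc2)[C@H]1[C@H]1C(=O)c2c(OCOC)cc(OCOC)cc2O[C@@H]1c1ccc(OC(=O)OC(C)(C)C)cc1 | intermediate
19 | CNP0138443.1, 2S,3R in both units | O=C1c2ccc(O)cc2O[C@H](c2ccc(O)cc2)[C@H]1[C@H]1C(=O)c2c(O)cc(O)cc2O[C@@H]1c1ccc(O)cc1 | target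

## Step count and risks

Total steps: 15. Longest linear sequence: 10 steps (8, 9, 10, 11, 12, 13, 14, 15, 16, 18, 19, which is steps 6 to 15). The branch from 1 (steps 1 to 4, then 10 to 15) is equally long.

**Steps most likely to fail**

**1. Step 13 (proposed new method).**
- Energy transfer may be slow because the bridge holds the two aryl rings of the alkyne twisted, which raises its triplet energy.
- The 1,4-diradical may fragment by loss of the β-aryloxy group, or revert with scrambling of the alkene geometry.
- The sensitiser may abstract hydrogen from the doubly activated C2–H bonds.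
- The cyclobutene may open onward to the diene.
- A wrong alkene face or scrambled geometry would not be fatal, because every C3 error becomes epimerisable after step 14.

Fallback, from 15 back to 16, uses π-acid catalysis in place of excited-state chemistry. A cationic complex of monovalent gold, [Au(NCMe)(P(t-Bu)2(biphenyl-2-yl))]SbF6 (5 mol %), is used in CH2Cl2 at 0 °C to rt. It activates the alkyne, the alkene attacks in a 6-exo-dig mode to give a cyclopropyl gold carbene, and ring expansion gives the cyclobutene. This is the known [2+2] cycloisomerisation of 1,7-enynes that carry aryl alkynes. It is stereospecific in the alkene and subject to the same facial bias of the macrocycle. No new compound is made.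

**2. Step 12.**
- Oligomerisation may compete with ring closure.
- If ring closure is slow, the activated benzylic–allylic carbinol may ionise, with loss of configuration or allylic transposition.

Fallback, from 5, 7 and 11 back to 15, closes the ring at carbon instead of oxygen, so that both ethers are made intermolecularly at normal concentration.
- Mitsunobu reaction of 7 with surplus 5 gives the iodoaryl mono-ether F1.
- Et3N·3HF frees 2-ethynyl-3,5-bis(methoxymethoxy)phenol F2 from 11.
- A second Mitsunobu reaction of F1 with F2 gives the open-chain iodo alkyne diether F3.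
- An intramolecular Sonogashira coupling (Pd(PPh3)4, CuI, Et3N, THF, rt, high dilution) forms the C4a(A)–C4(A) bond and gives 15.
- Only a tertiary amine is used, and the reaction is run at room temperature. This spares the carbonates and keeps zerovalent palladium from ionising the allylic aryl ethers or starting a 5-exo Heck closure.

**3. Step 14.**
- Ozone may attack the electron-rich MOM-bearing rings in competition with the alkene.
- The strained alkene may be lost by electrocyclic opening during handling.

Fallback, from 16 back to 18, is dye-sensitised photooxygenation (tetraphenylporphyrin, O2, green light, CH2Cl2, −40 °C, then warming). Singlet oxygen leaves alkoxyarenes alone and adds [2+2] to electron-rich diaryl alkenes whose allylic hydrogens are badly placed for the ene reaction, as is known for 1,2-diarylcyclobutenes. It gives the 1,2-dioxetane F4, which cleaves on warming to the two ketones of 18. Either face isomer of the dioxetane leads to the same product.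

## Further compounds

F0 | step 13 | none | none
F1 | step 12 | (1R,4S,2E)-1,4-bis[4-(tert-butoxycarbonyloxy)phenyl]-4-[2-iodo-5-(methoxymethoxy)phenoxy]but-2-en-1-ol | O[C@@H](c1ccc(OC(=O)OC(C)(C)C)cc1)/C=C/[C@@H](c1ccc(OC(=O)OC(C)(C)C)cc1)Oc1cc(OCOC)ccc1I
F2 | step 12 | 2-ethynyl-3,5-bis(methoxymethoxy)phenol | C#Cc1c(O)cc(OCOC)cc1OCOC
F3 | step 12 | (1S,4S,2E)-1,4-di-Ar-but-2-ene-1,4-diyl diether of F2 and 7 (open-chain iodo alkyne) | C#Cc1c(OCOC)cc(OCOC)cc1O[C@H](c1ccc(OC(=O)OC(C)(C)C)cc1)/C=C/[C@@H](c1ccc(OC(=O)OC(C)(C)C)cc1)Oc1cc(OCOC)ccc1I
F4 | step 14 | 1,2-dioxetane across C4(A)–C4(B) of 16 (face isomer with O–O syn to C2(A) written; the other converges) | O4[C@@]13c2ccc(OCOC)cc2O[C@H](c2ccc(OC(=O)OC(C)(C)C)cc2)[C@H]1[C@H]1[C@]3(O4)c2c(OCOC)cc(OCOC)cc2O[C@@H]1c1ccc(OC(=O)OC(C)(C)C)cc1
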